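## Structural features

The target is a trans-fused decalin of the eremophilane type (numbering used throughout: ring A = C1–C5 and C10, ring B = C5–C10, β = the face of the C5 methyl). It carries methyls on C4 and C5, a tiglate on C3, an isopropenyl group on C7, a ketone at C8 and a senecioate on C9. Its six stereocentres (3R,4R,5R,7S,9S,10R) form a contiguous run C3–C4–C5–C10–C9, with C7 beyond the C8 carbonyl, and the quaternary C5 lies between the stereocentres C4 and C10. In the chair–chair decalin the C5 methyl (β) and H10 (α) are axial, while the 3α-ester, the 4β-methyl, the 7α-isopropenyl group and the 9α-ester are all equatorial. Ring B is the fragile part: the isopropenyl ketone is β,γ-unsaturated and conjugates or epimerises at C7 with acid or base, the α-acyloxy ketone can enolise or shift its acyl group, and the two unsaturated esters must be placed on the right oxygens. The real difficulty is the quaternary C5 and the C7–C8–C9 array, where the axial C5 methyl shields the β face of C7 and C9; this helps the C7–C bond to form from the α face but makes awkward the C9–H bond that a ketone reduction must form from the β face. The key step exploits the fact that C5 and C10 are the β- and α-carbons of a C9 carbonyl in ring B, so a conjugate addition to a 3-methylcyclohexenone creates C5 with a vinyl group (C4, C15) and alkylation of the enolate puts an allyl group (C1–C3) on C10. The two arms are then vicinal, so a C3–C4 closure makes ring A and turns C15 into the C4 methyl, while the C9 carbonyl stays available to reach C7 and C8.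

## Logic of the disconnections

26 ⇒ 25. No skeletal bond is cut; the C8 carbonyl is taken back to a C8 hydroxyl. The carbonyl is what makes C7–H and C9–H acidic, so removing it makes the β,γ-alkene and the α-acyloxy group inert in all earlier steps. The forward step must be a neutral oxidation that neither enolises the product nor moves the acyl group from O9 to O8.

25 ⇒ 24 ⇒ 22 + 23. The O9–acyl bond is cut, with O8 held as a silyl ether. The two vicinal oxygens are thus told apart by the order in which they appear, not by selective chemistry on a diol. 22 has one free hydroxyl and 23 is commercial. The forward steps must acylate a hindered alcohol without deconjugating the acyl group and remove the silyl group without acyl migration.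

22 ⇒ 21. The C9–H bond is cut (alcohol back to ketone). The C9 carbonyl is kept this long because it gives access to C7 and C8 in the preceding steps. The demand is severe: hydride must enter from the β face of C9, syn to the axial C5 methyl, and the axial 8α-silyloxy group is relied on to block the α face.

21 ⇒ 19 (through 20). The C8–O bond is cut back to a C8=C9 enol ether. An enol ether is the only alkene in the molecule electron-rich enough to be oxidised selectively. One oxygen and the C8 stereocentre are removed. The forward step needs α-face oxygen transfer that leaves the isopropenyl and tiglate alkenes alone.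

19 ⇒ 17 + 18. The C7–C11 bond is cut. C7 is β to the C9 carbonyl, so the isopropenyl group arrives intact by conjugate addition and the enolate is formed with the C8=C9 regiochemistry needed above. Three carbons and the C7 stereocentre are removed. The addition must occur from the α face and the enolate must be trapped on oxygen.

17 ⇒ 15 (through 16). The C7=C8 π bond is removed, returning to the saturated ketone. The demand is enolisation toward the C8 methylene and not toward C10.

15 ⇒ 14 ⇒ 12 + 13. The O3–acyl bond is cut and the C9 ketone is masked as a ketal. The ester is installed as soon as O3 exists, so no protecting group is spent on it. The forward unmasking must also let C10 settle into the trans ring fusion.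

12 ⇒ 11. The C3–C4 bond is cut, opening ring A to a C3 aldehyde and the C4=C15 vinyl group. A reductive closure of this bond creates the C3 hydroxyl and the C4 methyl together. A ring and two stereocentres are removed. The forward step is a 6-exo radical addition to an unactivated alkene beside a quaternary carbon, and C9 must not be a free ketone.

11 ⇒ 10 ⇒ 9 ⇒ 8. The C3–O bond and the ketal C–O bonds are cut, leaving the allyl and vinyl arms on a cyclohexanone. The hydration must choose the allyl over the vinyl terminus.

8 ⇒ 3 + 4 + 5 (through 6 and 7). C4–C5 and C1–C10 are cut. Both bonds flank the C9 carbonyl, so one conjugate addition and enolate alkylation assembles all of ring B with the C1–C3 and C4/C15 arms from three small achiral pieces. The forward step must create the quaternary C5 with absolute control and alkylate a hindered enolate on carbon.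

3 ⇒ 1 + 2. The Al–vinyl bond is cut to two commercial organometallics; the only requirement is clean transmetalation.

## Other disconnections considered

Alternative 1: The cut is C7–C8 of ring B, made last. A ring A substrate already carrying both esters, the C8 aldehyde and a prenyl group on C5 would close with an alkylaluminium chloride Lewis acid by a carbonyl-ene reaction to the homoallylic alcohol A1. One oxidation would then give 26.
- In favour: ring B, the C7 stereocentre and the isopropenyl group arise together under non-basic conditions, and a chair transition state should place the C7 and C8 substituents trans-diequatorial.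
- Equal to the chosen plan: the sensitive ketone appears only in the final oxidation.
- Better than the chosen plan: the isopropenyl group arrives without an organocopper step and without a hydride reduction at C9.
- Against: the substrate is an α-acyloxy aldehyde, prone to epimerisation at C9 or elimination under the Lewis acid. C3, C4, C5, C10 and C9 would all have to be set on a monocyclic ring without the conformational bias of the decalin. The quaternary C5 would not be addressed by the key step at all. The Lewis acid can also engage the two unsaturated esters or divert the ene reaction to a Prins-type chloride capture.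
- Step economy: the key step is more convergent than step 2, but the route to its substrate should be longer than the fourteen steps that follow step 2.

Alternative 2: The cuts are C5–C10 and C6–C7. An open-chain substrate with an (E)-β-methyl enal tethered through C1–C4 to a 2-silyloxy diene would undergo an intramolecular Diels–Alder reaction to A2, closing both rings at once.
- Better than the chosen plan in ring construction: both rings, the quaternary C5 and the ring fusion form in one concerted step, where the chosen plan needs two separate closures.
- Better at C8/C9: the C8 silyl enol ether in A2 is regiodefined toward C9, so α-face oxygenation would give the 9α-oxygen and the C8 ketone directly, with no β-face hydride delivery.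
- Against: the formyl group on C6 is a carbon the target lacks and must be excised later. The dienophile is trisubstituted and must form a quaternary centre. Trans versus cis fusion in this kind of triene cyclisation is not strongly biased. The C3 and C4 stereocentres must be made in the acyclic tether and then control the facial sense. The isopropenyl group would have to be attached at C7 by enolate chemistry next to the C8 ketone, which is less reliable than the conjugate addition of step 10.
- Mechanism and step economy: one pericyclic step against two polar bond formations. The saving is probably offset by assembling a stereodefined triene and removing the extra carbon.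

Alternative 3: The cut is the transannular C5–C10 bond of a cyclodecene. A strong protic acid would protonate the C5 exocyclic methylene, the tertiary cation would be attacked across the ring by C10 of the (E)-alkene, and the carbamate oxygen on C8 would capture C9 to give the cyclic carbonate A3.
- Better than the chosen plan at C8/C9: the ring fusion, the quaternary C5 and the cis-8α,9α-dioxygen pattern arise together by a stereospecific anti addition across the alkene.
- Equal: the quaternary methyl arrives by simple protonation and costs nothing.
- Against: a functionalised ten-membered ring must be built first. The ring-fusion geometry depends on which conformer of that ring reacts. The cation can eliminate, be captured by the acid or shift hydride. An isopropenyl group could not be present during the cation step and would have to be added afterwards. Turning the carbonate into a C8 ketone and a C9 ester costs several steps.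
- Mechanism and step economy: the key step is more powerful than step 2, but the medium-ring precursor makes the whole plan longer and less predictable than conjugate addition to a commercial enone.

Key step: step 2

Remark: the (2R,3R) configuration of 8 corresponds to 5R,10R of 26 (C5 methyl β, H10 α), so no structure is corrected; the one design change is that C9 is masked as a ketal before the divalent-samarium step, because a free C9 ketone would undergo pinacol coupling with the C3 aldehyde.

## Route

Step 1
Reactants: 1 vinylmagnesium bromide; 2 diisobutylaluminium chloride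
Product: 3 diisobutyl(vinyl)aluminium
Conditions: THF/hexane, 0 °C → rt; supernatant used directly
Reagents that add atoms: none
Why: Magnesium-to-aluminium transmetalation (salt metathesis) driven by precipitation of the magnesium halide; the mixed alane transfers its sp2 vinyl group in preference to isobutyl in the copper-catalysed step.

Step 2
Reactants: 3 diisobutyl(vinyl)aluminium; 4 3-methylcyclohex-2-en-1-one; 5 3-iodoprop-1-ene
Product: 8 (2R,3R)-2-allyl-3-methyl-3-vinylcyclohexan-1-one, via aluminium enolate 6 (not isolated), via lithium aluminate enolate 7 (not isolated)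
Conditions: Cu(OTf)2 (5 mol %), chiral sulfonate-bearing imidazolinium salt (NHC precursor, 6 mol %) pre-treated with Ag2O, THF, −30 → 4 °C; MeLi, −30 °C; then 5, DMPU, −30 °C → rt; aq. NH4Cl
Reagents that add atoms: none
Why: The vinyl group passes from aluminium to the NHC-bound copper, the alane activates the enone, and addition to the β-carbon followed by reductive elimination from a trivalent copper intermediate forms C4–C5 and leaves the aluminium enolate 6. The closest known reaction type is the copper–NHC-catalysed enantioselective conjugate addition of alkenylaluminium reagents to β-substituted cyclohexenones, combined with alkylation of the derived aluminate enolate. C5 is set by the chiral carbene ligand (catalyst control; the ligand enantiomer is chosen to give R). MeLi converts the weakly nucleophilic 6 into the aluminate 7, which is C-allylated by 5 in an SN2 reaction to form C1–C10; the enolate is regiodefined, so C8 is untouched. C10 is set by the substrate through axial attack on the half-chair enolate anti to the pseudo-axial C5 substituent, which should favour allyl trans to vinyl only moderately; because C10 is α to the C9 carbonyl it is corrected in step 8. No ring is closed. The step needs 1,4- over 1,2-addition (copper catalysis on a β-substituted enone), vinyl over isobutyl transfer (sp2 groups move faster from aluminium to copper) and a single C-allylation (soft allylic iodide; C10 of the product is flanked by the quaternary C5 and is not re-enolised at low temperature).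

Step 3
Reactants: 8 (2R,3R)-2-allyl-3-methyl-3-vinylcyclohexan-1-one
Product: 9 (6R,7R)-6-allyl-7-methyl-7-vinyl-1,4-dioxaspiro[4.5]decane
Conditions: TMSOCH2CH2OTMS, TMSOTf (cat.), CH2Cl2, −78 → −20 °C
Reagents that add atoms: 1,2-bis(trimethylsilyloxy)ethane, C[Si](C)(C)OCCO[Si](C)(C)C
Why: Silyl-triflate-catalysed ketalisation with the bis-silyl ether is driven by formation of the disiloxane and works at low temperature on hindered ketones without enolising C10; the ketal prevents pinacol coupling of C9 with the C3 aldehyde in step 6.

Step 4
Reactants: 9 (6R,7R)-6-allyl-7-methyl-7-vinyl-1,4-dioxaspiro[4.5]decane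
Product: 10 3-[(6R,7R)-7-methyl-7-vinyl-1,4-dioxaspiro[4.5]decan-6-yl]propan-1-ol
Conditions: disiamylborane (from BH3·SMe2 and 2-methylbut-2-ene), THF, 0 °C; then NaOH, H2O2
Reagents that add atoms: hydrogen peroxide, OO
Why: Anti-Markovnikov hydroboration–oxidation; the bulky dialkylborane reacts with the unhindered allyl terminus far faster than with the vinyl group on the quaternary C5.

Step 5
Reactants: 10 3-[(6R,7R)-7-methyl-7-vinyl-1,4-dioxaspiro[4.5]decan-6-yl]propan-1-ol
Product: 11 3-[(6R,7R)-7-methyl-7-vinyl-1,4-dioxaspiro[4.5]decan-6-yl]propanal
Conditions: Dess–Martin periodinane, CH2Cl2, rt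
Reagents that add atoms: none
Why: Dess–Martin oxidation of a primary alcohol to the aldehyde under neutral conditions; ketal and vinyl group are inert and C2 carries no stereocentre.

Step 6
Reactants: 11 3-[(6R,7R)-7-methyl-7-vinyl-1,4-dioxaspiro[4.5]decan-6-yl]propanal
Product: 12 9,9-(ethylenedioxy)-11,12,13-trinor-10αH-eremophilan-3α-ol (trans-decalin, 4β,5β-dimethyl)
Conditions: SmI2 (2.5 equiv), HMPA, t-BuOH, THF, 0 °C, high dilution
Reagents that add atoms: none
Why: SmI2-mediated ketyl–olefin cyclisation (6-exo-trig): the C3 ketyl adds to C4 through a chair with the C5 methyl axial and both the alkene terminus C15 and the bulky samarium alkoxide equatorial and anti, giving the 3α-oxygen and 4β-CH2 radical, which is reduced and protonated to the C4 methyl. C5 is quaternary, so no allylic 1,5-hydrogen shift can compete, and any C10 epimer of 11 should close through the same C5-anchored chair and converge in step 8.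

Step 7
Reactants: 12 9,9-(ethylenedioxy)-11,12,13-trinor-10αH-eremophilan-3α-ol; 13 (E)-2-methylbut-2-enoyl chloride
Product: 14 9,9-(ethylenedioxy)-11,12,13-trinor-10αH-eremophilan-3α-yl (E)-2-methylbut-2-enoate
Conditions: pyridine, DMAP (cat.), CH2Cl2, 0 °C → rt
Reagents that add atoms: none
Why: DMAP-catalysed acylation of the unhindered equatorial 3α-alcohol; the (E)-geometry of the tigloyl group is the stable one and is retained.

Step 8
Reactants: 14 9,9-(ethylenedioxy)-11,12,13-trinor-10αH-eremophilan-3α-yl (E)-2-methylbut-2-enoate
Product: 15 3α-[(E)-2-methylbut-2-enoyloxy]-11,12,13-trinor-10αH-eremophilan-9-one (trans-fused)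
Conditions: 2 M HCl, THF, 45 °C
Reagents that add atoms: water, O
Why: Acid hydrolysis of the dioxolane returns the C9 ketone, and acid-catalysed enolisation toward C10 equilibrates the ring fusion. The trans-fused isomer should be preferred, though only moderately, and any cis isomer is separated and resubmitted.

Step 9
Reactants: 15 3α-[(E)-2-methylbut-2-enoyloxy]-11,12,13-trinor-10αH-eremophilan-9-one
Product: 17 3α-[(E)-2-methylbut-2-enoyloxy]-11,12,13-trinor-10αH-eremophil-7-en-9-one, via trimethylsilyl enol ether 16 (not isolated)
Conditions: LiHMDS, TMSCl, THF, −78 °C; then Pd(OAc)2, MeCN, rt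
Reagents that add atoms: none
Why: Kinetic deprotonation at the C8 methylene (C10 is a hindered methine) with in-situ silylation gives the C8=C9 enol ether, and Saegusa–Ito oxidation (divalent palladium enolate, β-hydride elimination) gives the enone. The tiglate is a poor electrophile for the hindered amide at −78 °C.

Step 10
Reactants: 17 3α-[(E)-2-methylbut-2-enoyloxy]-11,12,13-trinor-10αH-eremophil-7-en-9-one; 18 isopropenylmagnesium bromide
Product: 19 9-(triethylsilyloxy)-3α-[(E)-2-methylbut-2-enoyloxy]-7βH,10αH-eremophila-8,11-diene (7α-isopropenyl)
Conditions: CuBr·SMe2 (20 mol %), Et3SiCl, DMPU, THF, −78 °C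
Reagents that add atoms: chlorotriethylsilane, CC[Si](Cl)(CC)CC
Why: Chlorosilane-accelerated copper-catalysed conjugate addition of the alkenyl Grignard reagent; the nucleophile enters at C7 from the α face, anti to the axial C5 methyl that is 1,3 to C7, and the enolate is trapped regiospecifically as the C8=C9 silyl enol ether. The trisubstituted tiglate is much less reactive than the enone.

Step 11
Reactants: 19 9-(triethylsilyloxy)-3α-[(E)-2-methylbut-2-enoyloxy]-7βH,10αH-eremophila-8,11-diene
Product: 21 8α-(triethylsilyloxy)-3α-[(E)-2-methylbut-2-enoyloxy]-7βH,10αH-eremophil-11-en-9-one, via silyloxy epoxide 20 (not isolated)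
Conditions: DMDO (1.05 equiv), acetone/CH2Cl2, −78 → 0 °C; then PhMe, 40 °C
Reagents that add atoms: dimethyldioxirane, CC1(C)OO1
Why: Rubottom oxidation: the electron-rich enol ether is epoxidised from the α face (anti to the C5 methyl over C9) in preference to the isopropenyl and tiglate alkenes, and ring opening of 20 with 1,4-silyl shift gives the 8α-silyloxy ketone.

Step 12
Reactants: 21 8α-(triethylsilyloxy)-3α-[(E)-2-methylbut-2-enoyloxy]-7βH,10αH-eremophil-11-en-9-one
Product: 22 8α-(triethylsilyloxy)-3α-[(E)-2-methylbut-2-enoyloxy]-7βH,10αH-eremophil-11-en-9α-ol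
Conditions: NaBH4, CeCl3·7H2O, MeOH/THF, −78 → −40 °C
Reagents that add atoms: none
Why: Luche reduction with a small hydride; the axial 8α-silyloxy group blocks the α face and, by the polar Felkin–Anh model, directs hydride anti to the C8–O bond. This should outweigh the syn-axial C5 methyl and give the equatorial 9α-alcohol; the low temperature limits silyl migration from O8 to O9.

Step 13
Reactants: 22 8α-(triethylsilyloxy)-3α-[(E)-2-methylbut-2-enoyloxy]-7βH,10αH-eremophil-11-en-9α-ol; 23 3-methylbut-2-enoyl chloride
Product: 24 9α-(3-methylbut-2-enoyloxy)-8α-(triethylsilyloxy)-3α-[(E)-2-methylbut-2-enoyloxy]-7βH,10αH-eremophil-11-ene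
Conditions: pyridine, DMAP, CH2Cl2, 0 → 40 °C
Reagents that add atoms: none
Why: DMAP-promoted acylation of the only free hydroxyl; pyridine as the sole base limits deconjugation of the senecioyl group through a vinylketene.

Step 14
Reactants: 24 9α-(3-methylbut-2-enoyloxy)-8α-(triethylsilyloxy)-3α-[(E)-2-methylbut-2-enoyloxy]-7βH,10αH-eremophil-11-ene
Product: 25 9α-(3-methylbut-2-enoyloxy)-3α-[(E)-2-methylbut-2-enoyloxy]-7βH,10αH-eremophil-11-en-8α-ol
Conditions: HF·pyridine, pyridine, THF, 0 °C
Reagents that add atoms: none
Why: Fluoride cleavage of the triethylsilyl ether under buffered, weakly acidic conditions that leave both unsaturated esters in place and disfavour acyl migration from O9 to O8.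

Step 15
Reactants: 25 9α-(3-methylbut-2-enoyloxy)-3α-[(E)-2-methylbut-2-enoyloxy]-7βH,10αH-eremophil-11-en-8α-ol
Product: 26 9α-(3-methylbut-2-enoyloxy)-3α-[(E)-2-methylbut-2-enoyloxy]-7βH,10αH-eremophil-11-en-8-one (3R,4R,5R,7S,9S,10R; CNP0375730.3)
Conditions: Dess–Martin periodinane, pyridine, CH2Cl2, 0 °C → rt
Reagents that add atoms: none
Why: Dess–Martin oxidation buffered with pyridine converts the axial 8α-alcohol to the ketone without enolisation, so the isopropenyl group stays β,γ to the carbonyl and C7 and C9 keep their equatorial configurations.

## Compound list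

1 | vinylmagnesium bromide | C=C[Mg]Br | starting material
2 | diisobutylaluminium chloride | CC(C)C[Al](Cl)CC(C)C | starting material
3 | diisobutyl(vinyl)aluminium | C=C[Al](CC(C)C)CC(C)C | intermediate
4 | 3-methylcyclohex-2-en-1-one | CC1=CC(=O)CCC1 | starting material
5 | 3-iodoprop-1-ene | C=CCI | starting material
6 | diisobutyl[(R)-3-methyl-3-vinylcyclohex-1-en-1-olato]aluminium | CC(C)C[Al](CC(C)C)OC1=C[C@@](C)(C=C)CCC1 | intermediate
7 | lithium diisobutyl(methyl)[(R)-3-methyl-3-vinylcyclohex-1-en-1-olato]aluminate | [Li+].CC(C)C[Al-](C)(CC(C)C)OC1=C[C@@](C)(C=C)CCC1 | intermediate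
8 | (2R,3R)-2-allyl-3-methyl-3-vinylcyclohexan-1-one | O=C1CCC[C@](C)(C=C)[C@H]1CC=C | intermediate
9 | (6R,7R)-6-allyl-7-methyl-7-vinyl-1,4-dioxaspiro[4.5]decane | O1CCOC12CCC[C@](C)(C=C)[C@H]2CC=C | intermediate
10 | 3-[(6R,7R)-7-methyl-7-vinyl-1,4-dioxaspiro[4.5]decan-6-yl]propan-1-ol | O1CCOC12CCC[C@](C)(C=C)[C@H]2CCCO | intermediate
11 | 3-[(6R,7R)-7-methyl-7-vinyl-1,4-dioxaspiro[4.5]decan-6-yl]propanal | O1CCOC12CCC[C@](C)(C=C)[C@H]2CCC=O | intermediate
12 | 9,9-(ethylenedioxy)-11,12,13-trinor-10αH-eremophilan-3α-ol | C1C[C@]2(C)[C@@H](C)[C@H](O)CC[C@H]2C3(OCCO3)C1 | intermediate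
13 | (E)-2-methylbut-2-enoyl chloride (tigloyl chloride) | C/C=C(\C)C(=O)Cl | starting material
14 | 9,9-(ethylenedioxy)-11,12,13-trinor-10αH-eremophilan-3α-yl (E)-2-methylbut-2-enoate | C1C[C@]2(C)[C@@H](C)[C@H](OC(=O)/C(C)=C/C)CC[C@H]2C3(OCCO3)C1 | intermediate
15 | 3α-[(E)-2-methylbut-2-enoyloxy]-11,12,13-trinor-10αH-eremophilan-9-one | C1C[C@]2(C)[C@@H](C)[C@H](OC(=O)/C(C)=C/C)CC[C@H]2C(=O)C1 | intermediate
16 | 9-(trimethylsilyloxy)-3α-[(E)-2-methylbut-2-enoyloxy]-11,12,13-trinor-10αH-eremophil-8-ene | C1C[C@]2(C)[C@@H](C)[C@H](OC(=O)/C(C)=C/C)CC[C@H]2C(O[Si](C)(C)C)=C1 | intermediate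
17 | 3α-[(E)-2-methylbut-2-enoyloxy]-11,12,13-trinor-10αH-eremophil-7-en-9-one | O=C1C=CC[C@]2(C)[C@@H](C)[C@H](OC(=O)/C(C)=C/C)CC[C@@H]12 | intermediate
18 | isopropenylmagnesium bromide | C=C(C)[Mg]Br | starting material
19 | 9-(triethylsilyloxy)-3α-[(E)-2-methylbut-2-enoyloxy]-7βH,10αH-eremophila-8,11-diene | C=C(C)[C@@H]1C[C@]2(C)[C@@H](C)[C@H](OC(=O)/C(C)=C/C)CC[C@H]2C(O[Si](CC)(CC)CC)=C1 | intermediate
20 | 8α,9α-epoxy-9β-(triethylsilyloxy)-3α-[(E)-2-methylbut-2-enoyloxy]-7βH,10αH-eremophil-11-ene | C=C(C)[C@@H]1C[C@]2(C)[C@@H](C)[C@H](OC(=O)/C(C)=C/C)CC[C@H]2[C@]3(O[Si](CC)(CC)CC)O[C@@H]31 | intermediate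
21 | 8α-(triethylsilyloxy)-3α-[(E)-2-methylbut-2-enoyloxy]-7βH,10αH-eremophil-11-en-9-one | C=C(C)[C@@H]1C[C@]2(C)[C@@H](C)[C@H](OC(=O)/C(C)=C/C)CC[C@H]2C(=O)[C@@H]1O[Si](CC)(CC)CC | intermediate
22 | 8α-(triethylsilyloxy)-3α-[(E)-2-methylbut-2-enoyloxy]-7βH,10αH-eremophil-11-en-9α-ol | C=C(C)[C@@H]1C[C@]2(C)[C@@H](C)[C@H](OC(=O)/C(C)=C/C)CC[C@H]2[C@H](O)[C@@H]1O[Si](CC)(CC)CC | intermediate
23 | 3-methylbut-2-enoyl chloride (senecioyl chloride) | CC(C)=CC(=O)Cl | starting material
24 | 9α-(3-methylbut-2-enoyloxy)-8α-(triethylsilyloxy)-3α-[(E)-2-methylbut-2-enoyloxy]-7βH,10αH-eremophil-11-ene | C=C(C)[C@@H]1C[C@]2(C)[C@@H](C)[C@H](OC(=O)/C(C)=C/C)CC[C@H]2[C@H](OC(=O)C=C(C)C)[C@@H]1O[Si](CC)(CC)CC | intermediate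
25 | 9α-(3-methylbut-2-enoyloxy)-3α-[(E)-2-methylbut-2-enoyloxy]-7βH,10αH-eremophil-11-en-8α-ol | C=C(C)[C@@H]1C[C@]2(C)[C@@H](C)[C@H](OC(=O)/C(C)=C/C)CC[C@H]2[C@H](OC(=O)C=C(C)C)[C@@H]1O | intermediate
26 | 9α-(3-methylbut-2-enoyloxy)-3α-[(E)-2-methylbut-2-enoyloxy]-7βH,10αH-eremophil-11-en-8-one (CNP0375730.3) | C=C(C)[C@@H]1C[C@]2(C)[C@@H](C)[C@H](OC(=O)/C(C)=C/C)CC[C@H]2[C@H](OC(=O)C=C(C)C)C1=O | target

## Step count and least certain steps

Total: 15 steps. Longest linear sequence: 15 steps (1 → 26; 14 steps from 4).

Step 2 (key step). The likely failures are incomplete C-alkylation of the hindered aluminate enolate (protonation on work-up instead of allylation), competing isobutyl transfer, and weaker enantiofacial control with the small unsubstituted vinyl group. The fallback keeps the conjugate addition but forms C1–C10 differently. It sets out from 4 (with 3) and returns at 8. The aluminium enolate 6 is trapped on oxygen with allyl chloroformate to give allyl (R)-3-methyl-3-vinylcyclohex-1-en-1-yl carbonate F1. F1 then undergoes decarboxylative Tsuji allylation with Pd(PPh3)4 in THF to give 8, the allyl group being delivered regiospecifically to C10 through a π-allyl palladium enolate.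

Step 6. The likely failure is slow 6-exo addition of the ketyl to the unactivated vinyl group beside the quaternary C5, so that simple reduction of the aldehyde or pinacol dimerisation takes over; C3/C4 selectivity could also erode. The fallback sets out from 10 and returns at 12, forming C3–C4 as an alkene and setting both stereocentres afterwards.
- Wacker oxidation of the vinyl group (PdCl2, CuCl, O2, DMF/H2O) gives 3-[(6R,7S)-7-acetyl-7-methyl-1,4-dioxaspiro[4.5]decan-6-yl]propan-1-ol F2.
- Dess–Martin oxidation gives the keto aldehyde 3-[(6R,7S)-7-acetyl-7-methyl-1,4-dioxaspiro[4.5]decan-6-yl]propanal F3.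
- McMurry coupling (TiCl3(DME)1.5, Zn–Cu, DME, reflux, slow addition) closes ring A to 9,9-(ethylenedioxy)-11,12,13-trinor-10αH-eremophil-3-ene F4.
- Hydroboration–oxidation (BH3·THF; NaOH, H2O2) adds H and OH syn from the α face, anti to the C5 methyl, with boron on the less substituted C3, and gives 12.

Step 8. The likely failure is an insufficient thermodynamic bias: the angular methyl lowers the usual preference for a trans-fused 1-decalone, so the equilibrium may leave a sizeable share of the cis isomer, and acid may also erode a good kinetic ratio from step 2. The fallback relies on kinetic control and separation at the monocyclic stage; it sets out from 8 and returns at 8. The C10 epimer (2S,3R)-2-allyl-3-methyl-3-vinylcyclohexan-1-one F5 is removed by chromatography and recycled by DBU in toluene, which re-forms the mixture of 8 and F5. Step 8 is then run as a non-equilibrating ketal cleavage (PPTS, wet acetone, rt), so that the C10 configuration from step 2 is carried unchanged into 15.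

Step 10. The likely failures are attack of the Grignard reagent on the tiglate, or addition from the wrong face. The fallback sets out from 17 and returns at 19 and uses an ester-tolerant catalytic addition. Hayashi–Miyaura addition of isopropenylboronic acid pinacol ester with [Rh(cod)OH]2 in dioxane/H2O at 50 °C gives 7α-isopropenyl-3α-[(E)-2-methylbut-2-enoyloxy]-7βH,10αH-eremophil-11-en-9-one F6. Kinetic enolisation at C8 (LiHMDS, Et3SiCl, THF, −78 °C) then gives 19.

Step 12. The likely failure is poor facial selectivity: hydride entering from the α face, driven by the syn-axial C5 methyl, gives the axial 9β-alcohol; base-induced silyl migration from O8 to O9 is a second risk. The fallback uses that epimer productively by transposing the carbonyl and creating the C9–O bond from the α face; it sets out from 21 and returns at 26.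
- Reduction gives 8α-(triethylsilyloxy)-3α-[(E)-2-methylbut-2-enoyloxy]-7βH,10αH-eremophil-11-en-9β-ol F7.
- Burgess dehydration (PhH, 50 °C) is a syn elimination; only H8β is cis to the 9β-oxygen (H10 is trans), so it gives the enol ether 8-(triethylsilyloxy)-3α-[(E)-2-methylbut-2-enoyloxy]-7βH,10αH-eremophila-8,11-diene F8.
- Rubottom oxidation of F8 (DMDO, then mild acid work-up) adds oxygen to C9 from the α face and gives 9α-hydroxy-3α-[(E)-2-methylbut-2-enoyloxy]-7βH,10αH-eremophil-11-en-8-one F9.
- Acylation of F9 with 23 and pyridine at 0 °C gives 26.

## Further compounds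

F1 | step 2 | allyl (R)-3-methyl-3-vinylcyclohex-1-en-1-yl carbonate | C=CCOC(=O)OC1=C[C@@](C)(C=C)CCC1
F2 | step 6 | 3-[(6R,7S)-7-acetyl-7-methyl-1,4-dioxaspiro[4.5]decan-6-yl]propan-1-ol | O1CCOC12CCC[C@](C)(C(C)=O)[C@H]2CCCO
F3 | step 6 | 3-[(6R,7S)-7-acetyl-7-methyl-1,4-dioxaspiro[4.5]decan-6-yl]propanal | O1CCOC12CCC[C@](C)(C(C)=O)[C@H]2CCC=O
F4 | step 6 | 9,9-(ethylenedioxy)-11,12,13-trinor-10αH-eremophil-3-ene | C1C[C@]2(C)C(C)=CCC[C@H]2C3(OCCO3)C1
F5 | step 8 | (2S,3R)-2-allyl-3-methyl-3-vinylcyclohexan-1-one | O=C1CCC[C@](C)(C=C)[C@@H]1CC=C
F6 | step 10 | 7α-isopropenyl-3α-[(E)-2-methylbut-2-enoyloxy]-7βH,10αH-eremophil-11-en-9-one | C=C(C)[C@@H]1C[C@]2(C)[C@@H](C)[C@H](OC(=O)/C(C)=C/C)CC[C@H]2C(=O)C1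
F7 | step 12 | 8α-(triethylsilyloxy)-3α-[(E)-2-methylbut-2-enoyloxy]-7βH,10αH-eremophil-11-en-9β-ol | C=C(C)[C@@H]1C[C@]2(C)[C@@H](C)[C@H](OC(=O)/C(C)=C/C)CC[C@H]2[C@@H](O)[C@@H]1O[Si](CC)(CC)CC
F8 | step 12 | 8-(triethylsilyloxy)-3α-[(E)-2-methylbut-2-enoyloxy]-7βH,10αH-eremophila-8,11-diene | C=C(C)[C@@H]1C[C@]2(C)[C@@H](C)[C@H](OC(=O)/C(C)=C/C)CC[C@H]2C=C1O[Si](CC)(CC)CC
F9 | step 12 | 9α-hydroxy-3α-[(E)-2-methylbut-2-enoyloxy]-7βH,10αH-eremophil-11-en-8-one | C=C(C)[C@@H]1C[C@]2(C)[C@@H](C)[C@H](OC(=O)/C(C)=C/C)CC[C@H]2[C@H](O)C1=O
A1 | alternative 1 | 9α-(3-methylbut-2-enoyloxy)-3α-[(E)-2-methylbut-2-enoyloxy]-7βH,10αH-eremophil-11-en-8β-ol | C=C(C)[C@@H]1C[C@]2(C)[C@@H](C)[C@H](OC(=O)/C(C)=C/C)CC[C@H]2[C@H](OC(=O)C=C(C)C)[C@H]1O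
A2 | alternative 2 | 6β-formyl-3α-(triisopropylsilyloxy)-8-(tert-butyldimethylsilyloxy)-11,12,13-trinoreremophil-8-ene | C1[C@@H](C=O)[C@]2(C)[C@@H](C)[C@H](O[Si](C(C)C)(C(C)C)C(C)C)CC[C@H]2C=C1O[Si](C)(C)C(C)(C)C
A3 | alternative 3 | 3α-(triisopropylsilyloxy)-11,12,13-trinoreremophilane-8α,9α-diol cyclic carbonate | C1C[C@]2(C)[C@@H](C)[C@H](O[Si](C(C)C)(C(C)C)C(C)C)CC[C@H]2[C@H](OC(=O)O3)[C@@H]13
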